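## Retrosynthetic overview

1. Target ⇐ O-palmitoylation of the (20E)-ylidene tetronate. The butenolide is the only ring built and is closed last, by a Lacey–Dieckmann reaction (C22–C23) of an (E)-enol propanoate.
2. Enol propanoate ⇐ C20=C21 bond from the (S)-2-methyl aldehyde and an α-(propanoyloxy)phosphonate carbanion, used as an acyl anion equivalent of an α-keto ester. This step fixes 20E.
3. (S)-Aldehyde ⇐ oxidation of the alcohol obtained by Ru–BINAP hydrogenation (sets 18S) of the terminal (E)-allylic alcohol.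
4. Allylic alcohol ⇐ SeO2 oxidation of ambliofuran ⇐ copper-catalysed coupling of furan-3-ylmethylmagnesium chloride with (2E,6E)-farnesyl chloride (7E and 12E are bought).
5. Ring order: furan purchased intact, then the butenolide in the final step.

Assumption: the SMILES is taken literally as 18S, 7E, 12E and 20E (ring oxygen trans to the chain across the exocyclic double bond); locants follow variabilin numbering (furan C1–C4, chain C5–C20, butenolide C21–C24).

## Route

Step 1
Reactants: 1 furan-3-ylmethanol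
Product: 2 3-(chloromethyl)furan
Conditions: SOCl2 (1.1 equiv), pyridine (1.1 equiv), Et2O, 0 °C, 1 h; used cold, not stored
Reagents that add atoms: thionyl chloride, O=S(Cl)Cl
Why: Chlorodehydroxylation of a primary furylmethyl alcohol through its chlorosulfite (Darzens procedure), with pyridine keeping HCl away from the acid-sensitive furan.

Step 2
Reactants: 2 3-(chloromethyl)furan; 3 (2E,6E)-farnesyl chloride
Product: 5 ambliofuran (3-[(3E,7E)-4,8,12-trimethyltrideca-3,7,11-trien-1-yl]furan), via furan-3-ylmethylmagnesium chloride 4 (not isolated)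
Conditions: Mg turnings, THF, 0 °C to rt; then 3, Li2CuCl4 (3 mol %), THF, −10 to 0 °C
Reagents that add atoms: none
Why: Grignard formation followed by Kochi-type copper-catalysed cross-coupling, which displaces a primary allylic chloride by direct SN2 attack and keeps both E double bonds (the same coupling makes dendrolasin from geranyl chloride).

Step 3
Reactants: 5 ambliofuran
Product: 6 (2E,6E,10E)-13-(furan-3-yl)-2,6,10-trimethyltrideca-2,6,10-trien-1-ol
Conditions: SeO2 (0.3 equiv), t-BuOOH (3 equiv), salicylic acid (0.1 equiv), CH2Cl2, 0 °C to rt, stopped near 60% conversion; 5 recovered and recycled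
Reagents that add atoms: selenium dioxide, O=[Se]=O; tert-butyl hydroperoxide, CC(C)(C)OO
Why: Sharpless catalytic SeO2 allylic oxidation (ene reaction then [2,3]-sigmatropic shift) prefers the E-methyl of the terminal isopropylidene unit of a polyprenyl chain and gives the (E)-allylic alcohol; the analogous terminal oxidation of dendrolasin suggests the 3-alkylfuran survives.

Step 4
Reactants: 6 (2E,6E,10E)-13-(furan-3-yl)-2,6,10-trimethyltrideca-2,6,10-trien-1-ol
Product: 7 (2S,6E,10E)-13-(furan-3-yl)-2,6,10-trimethyltrideca-6,10-dien-1-ol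
Conditions: Ru(OAc)2[(S)-BINAP] (1 mol %), H2 (100 atm), MeOH–H2O 95:5, 20 °C
Reagents that add atoms: none
Why: Noyori hydroxyl-directed asymmetric hydrogenation reduces only the double bond of the allylic alcohol (isolated trisubstituted alkenes and the furan do not chelate) and creates C18; the S ligand is predicted to give 18S by the face rule known for geraniol and nerol, to be confirmed by Mosher ester analysis.

Step 5
Reactants: 7 (2S,6E,10E)-13-(furan-3-yl)-2,6,10-trimethyltrideca-6,10-dien-1-ol
Product: 8 (2S,6E,10E)-13-(furan-3-yl)-2,6,10-trimethyltrideca-6,10-dienal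
Conditions: Dess–Martin periodinane (1.2 equiv), CH2Cl2, 0 °C to rt; NaHCO3/Na2S2O3 work-up; used at once
Reagents that add atoms: none
Why: Dess–Martin oxidation under near-neutral conditions gives the α-branched aldehyde without epimerising C18 and leaves furan and alkenes alone.

Step 6
Reactants: 9 ethyl glyoxylate (50% in toluene); 10 bis(2,2,2-trifluoroethyl) phosphite; 11 propanoic anhydride
Product: 13 ethyl 2-[bis(2,2,2-trifluoroethoxy)phosphoryl]-2-(propanoyloxy)acetate, via hydroxyphosphonate 12 (not isolated)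
Conditions: 9 + 10, toluene, 70 °C, 3 h; then 11 (1.3 equiv), Sc(OTf)3 (1 mol %), 0 °C to rt
Reagents that add atoms: none
Why: Pudovik (Abramov-type) hydrophosphonylation of the highly electrophilic glyoxylate followed by Lewis-acid-catalysed O-acylation, kept base-free so the α-hydroxyphosphonate does not undergo phospha-Brook rearrangement.

Step 7
Reactants: 8 (2S,6E,10E)-13-(furan-3-yl)-2,6,10-trimethyltrideca-6,10-dienal; 13 ethyl 2-[bis(2,2,2-trifluoroethoxy)phosphoryl]-2-(propanoyloxy)acetate
Product: 15 ethyl (2E,4S,8E,12E)-15-(furan-3-yl)-4,8,12-trimethyl-2-(propanoyloxy)pentadeca-2,8,12-trienoate, via potassium phosphonate carbanion 14 (not isolated)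
Conditions: 13 (1.3 equiv), KN(SiMe3)2 (1.25 equiv), 18-crown-6 (3 equiv), THF, −78 °C; then 8, −78 °C, 3 h
Reagents that add atoms: none
Why: Proposed new method: carbanion 14 carries the future enol oxygen on its nucleophilic carbon and so acts as an acyl anion equivalent of an α-keto ester (C21), which is joined to the aldehyde carbon C20 (two carbonyl-level, normally electrophilic carbons) in a Horner–Wadsworth–Emmons olefination; the trifluoroethyl phosphonate with dissociated potassium (Still–Gennari conditions) should make addition irreversible and elimination fast, so that, as with α-alkyl Still–Gennari reagents, the aldehyde residue ends cis to CO2Et and trans to the acyloxy group (2E), whereas ordinary dialkyl α-acyloxyphosphonoacetates (the closest known reaction, used to make 2-acyloxyacrylates) give mainly the other isomer; the weakly basic stabilised anion leaves C18 untouched.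

Step 8
Reactants: 15 ethyl (2E,4S,8E,12E)-15-(furan-3-yl)-4,8,12-trimethyl-2-(propanoyloxy)pentadeca-2,8,12-trienoate; 16 hexadecanoyl chloride
Product: 18 (2E)-2-[(2S,6E,10E)-13-(furan-3-yl)-2,6,10-trimethyltrideca-6,10-dien-1-ylidene]-4-methyl-5-oxo-2,5-dihydrofuran-3-yl hexadecanoate (CNP0269639.1), via lithium tetronate 17 (not isolated)
Conditions: 15 added to LiN(SiMe3)2 (2.1 equiv), THF, −78 to −20 °C; then 16 (2.3 equiv), DMAP (5 mol %), −78 to 0 °C
Reagents that add atoms: none
Why: Lacey–Dieckmann cyclisation, in which kinetic deprotonation of the unhindered propanoyl CH2 and 5-exo attack on the geminal ethyl ester close the butenolide (C22–C23) without touching C20=C21, so the 2E enol ester becomes the 20E ylidene (the known route from 2-acyloxyacrylates to pulvinones); the lithium tetronate is then O-acylated at O4 by 16, one equivalent of which scavenges the released ethoxide.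

## Compound list

1 | furan-3-ylmethanol | OCc1ccoc1 | starting material
2 | 3-(chloromethyl)furan | ClCc1ccoc1 | intermediate
3 | (2E,6E)-farnesyl chloride, (2E,6E)-1-chloro-3,7,11-trimethyldodeca-2,6,10-triene | CC(C)=CCC/C(C)=C/CC/C(C)=C/CCl | starting material
4 | furan-3-ylmethylmagnesium chloride | Cl[Mg]Cc1ccoc1 | intermediate
5 | ambliofuran, 3-[(3E,7E)-4,8,12-trimethyltrideca-3,7,11-trien-1-yl]furan | CC(C)=CCC/C(C)=C/CC/C(C)=C/CCc1ccoc1 | intermediate
6 | (2E,6E,10E)-13-(furan-3-yl)-2,6,10-trimethyltrideca-2,6,10-trien-1-ol | OC/C(C)=C/CC/C(C)=C/CC/C(C)=C/CCc1ccoc1 | intermediate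
7 | (2S,6E,10E)-13-(furan-3-yl)-2,6,10-trimethyltrideca-6,10-dien-1-ol | OC[C@@H](C)CCC/C(C)=C/CC/C(C)=C/CCc1ccoc1 | intermediate
8 | (2S,6E,10E)-13-(furan-3-yl)-2,6,10-trimethyltrideca-6,10-dienal | O=C[C@@H](C)CCC/C(C)=C/CC/C(C)=C/CCc1ccoc1 | intermediate
9 | ethyl glyoxylate | CCOC(=O)C=O | starting material
10 | bis(2,2,2-trifluoroethyl) phosphite | O=[PH](OCC(F)(F)F)OCC(F)(F)F | starting material
11 | propanoic anhydride | CCC(=O)OC(=O)CC | starting material
12 | ethyl 2-[bis(2,2,2-trifluoroethoxy)phosphoryl]-2-hydroxyacetate | CCOC(=O)C(O)P(=O)(OCC(F)(F)F)OCC(F)(F)F | intermediate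
13 | ethyl 2-[bis(2,2,2-trifluoroethoxy)phosphoryl]-2-(propanoyloxy)acetate | CCOC(=O)C(OC(=O)CC)P(=O)(OCC(F)(F)F)OCC(F)(F)F | intermediate
14 | potassium carbanion of 13 | [K+].CCOC(=O)[C-](OC(=O)CC)P(=O)(OCC(F)(F)F)OCC(F)(F)F | intermediate
15 | ethyl (2E,4S,8E,12E)-15-(furan-3-yl)-4,8,12-trimethyl-2-(propanoyloxy)pentadeca-2,8,12-trienoate | CCC(=O)O/C(C(=O)OCC)=C/[C@@H](C)CCC/C(C)=C/CC/C(C)=C/CCc1ccoc1 | intermediate
16 | hexadecanoyl chloride (palmitoyl chloride) | CCCCCCCCCCCCCCCC(=O)Cl | starting material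
17 | lithium (2E)-2-[(2S,6E,10E)-13-(furan-3-yl)-2,6,10-trimethyltrideca-6,10-dien-1-ylidene]-4-methyl-5-oxo-2,5-dihydrofuran-3-olate | [Li+].[O-]C1=C(C)C(=O)O/C1=C/[C@@H](C)CCC/C(C)=C/CC/C(C)=C/CCc1ccoc1 | intermediate
18 | (2E)-2-[(2S,6E,10E)-13-(furan-3-yl)-2,6,10-trimethyltrideca-6,10-dien-1-ylidene]-4-methyl-5-oxo-2,5-dihydrofuran-3-yl hexadecanoate (CNP0269639.1) | CCCCCCCCCCCCCCCC(=O)OC1=C(C)C(=O)O/C1=C/[C@@H](C)CCC/C(C)=C/CC/C(C)=C/CCc1ccoc1 | target

## Step count and risks

Total steps: 8. Longest linear sequence: 7 (steps 1, 2, 3, 4, 5, 7, 8); step 6 is a one-step side branch.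

Most likely to fail, first: step 7. The olefination may give the 2Z enol ester (which would lead to the 20Z series) or react sluggishly with the α-branched aldehyde. The fallback sets out from 8 and comes back at 17. The lithium anion of purchased 4-methoxy-3-methylfuran-2(5H)-one (LiN(iPr)2, THF, −78 °C) is added to 8. From the adducts the erythro pair is separated by chromatography: (5R)-5-[(1R,2S,6E,10E)-13-(furan-3-yl)-1-hydroxy-2,6,10-trimethyltrideca-6,10-dien-1-yl]-4-methoxy-3-methylfuran-2(5H)-one together with its 5S,1′S diastereomer F1. Stereospecific anti-elimination of this pair (Tf2O, pyridine, CH2Cl2, −78 °C) gives (5E)-5-[(2S,6E,10E)-13-(furan-3-yl)-2,6,10-trimethyltrideca-6,10-dien-1-ylidene]-4-methoxy-3-methylfuran-2(5H)-one F2. Its methyl ether is cleaved with LiCl in DMF at 90 °C to lithium tetronate 17, which is acylated with 16 as in step 8.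

Second: step 4. The enantioselectivity of the Ru–BINAP hydrogenation is less well established for 2-methyl-2-alken-1-ols than for the geraniol type. The fallback sets out from 6 and comes back at 7. MnO2 (CH2Cl2) oxidises 6 to (2E,6E,10E)-13-(furan-3-yl)-2,6,10-trimethyltrideca-2,6,10-trienal F3. NaClO2/NaH2PO4/2-methyl-2-butene then gives (2E,6E,10E)-13-(furan-3-yl)-2,6,10-trimethyltrideca-2,6,10-trienoic acid F4. This tiglic-acid-type substrate is hydrogenated with Ru(OAc)2[(S)-H8-BINAP] (H2 2 atm, MeOH, 15 °C) to (2S,6E,10E)-13-(furan-3-yl)-2,6,10-trimethyltrideca-6,10-dienoic acid F5, and LiAlH4 (Et2O, 0 °C) reduces F5 to 7.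

Third: step 8. The base may deprotonate C18–H (epimerisation or deconjugation), the propanoate enolate may fragment to methylketene, or ethoxide may cleave the enol ester. The fallback closes the ring reductively instead of with base; it sets out from 12 and 8 and comes back at 18. Hydroxyphosphonate 12 is acylated with 2-bromopropanoyl bromide (Sc(OTf)3 cat.) to ethyl 2-[bis(2,2,2-trifluoroethoxy)phosphoryl]-2-[(2-bromopropanoyl)oxy]acetate F6. Olefination with 8 under the step 7 conditions gives ethyl (2E,4S,8E,12E)-2-[(2-bromopropanoyl)oxy]-15-(furan-3-yl)-4,8,12-trimethylpentadeca-2,8,12-trienoate F7. SmI2 (2.2 equiv, THF, −78 °C) then generates the ester enolate by C–Br reduction, and intramolecular Reformatsky-type acylation closes the ring; buffered work-up gives (5E)-5-[(2S,6E,10E)-13-(furan-3-yl)-2,6,10-trimethyltrideca-6,10-dien-1-ylidene]-4-hydroxy-3-methylfuran-2(5H)-one F8. This is O-acylated with 16 (Et3N, CH2Cl2, 0 °C) to 18.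

Further compounds

F1 | step 7 | (5R)-5-[(1R,2S,6E,10E)-13-(furan-3-yl)-1-hydroxy-2,6,10-trimethyltrideca-6,10-dien-1-yl]-4-methoxy-3-methylfuran-2(5H)-one (erythro; formed with its 5S,1′S diastereomer) | COC1=C(C)C(=O)O[C@@H]1[C@H](O)[C@@H](C)CCC/C(C)=C/CC/C(C)=C/CCc1ccoc1
F2 | step 7 | (5E)-5-[(2S,6E,10E)-13-(furan-3-yl)-2,6,10-trimethyltrideca-6,10-dien-1-ylidene]-4-methoxy-3-methylfuran-2(5H)-one | COC1=C(C)C(=O)O/C1=C/[C@@H](C)CCC/C(C)=C/CC/C(C)=C/CCc1ccoc1
F3 | step 4 | (2E,6E,10E)-13-(furan-3-yl)-2,6,10-trimethyltrideca-2,6,10-trienal | O=C/C(C)=C/CC/C(C)=C/CC/C(C)=C/CCc1ccoc1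
F4 | step 4 | (2E,6E,10E)-13-(furan-3-yl)-2,6,10-trimethyltrideca-2,6,10-trienoic acid | OC(=O)/C(C)=C/CC/C(C)=C/CC/C(C)=C/CCc1ccoc1
F5 | step 4 | (2S,6E,10E)-13-(furan-3-yl)-2,6,10-trimethyltrideca-6,10-dienoic acid | OC(=O)[C@@H](C)CCC/C(C)=C/CC/C(C)=C/CCc1ccoc1
F6 | step 8 | ethyl 2-[bis(2,2,2-trifluoroethoxy)phosphoryl]-2-[(2-bromopropanoyl)oxy]acetate | CCOC(=O)C(OC(=O)C(C)Br)P(=O)(OCC(F)(F)F)OCC(F)(F)F
F7 | step 8 | ethyl (2E,4S,8E,12E)-2-[(2-bromopropanoyl)oxy]-15-(furan-3-yl)-4,8,12-trimethylpentadeca-2,8,12-trienoate | CC(Br)C(=O)O/C(C(=O)OCC)=C/[C@@H](C)CCC/C(C)=C/CC/C(C)=C/CCc1ccoc1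
F8 | step 8 | (5E)-5-[(2S,6E,10E)-13-(furan-3-yl)-2,6,10-trimethyltrideca-6,10-dien-1-ylidene]-4-hydroxy-3-methylfuran-2(5H)-one | OC1=C(C)C(=O)O/C1=C/[C@@H](C)CCC/C(C)=C/CC/C(C)=C/CCc1ccoc1
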